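The cyclopentane ring (C1–C5) carries its oxygenated carbon C4 between C3 and the ring-fusion carbon C5, with the methyl-bearing quaternary C1 one carbon further: the pattern of a cyclopentenone. The route therefore rests on cutting C1–C2. A Nazarov cyclisation of a cross-conjugated dienone, C2=C3–C4(=O)–C5=C1, whose tetrasubstituted alkene C5=C1 already lies in the seven-membered ring (C1, C5–C10), closes the five-membered ring, sets the quaternary stereocentre C1 under control of a chiral Brønsted acid, and leaves the C4 ketone and a C5=C6 alkene for all later oxygenation. The precursor is an achiral vinyl 2,5-dimethylcyclohepta-1,4-dienyl ketone.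

Key step: step 5

Labels: target atom labels are used throughout: C1 (quaternary, CH3), C2 (OAc), C3, C4 (OH, i-Pr), C5 (ring-fusion H) in the five-membered ring; C6 (O-anisoyl), C7, C8 (CH3)=C9, C10 in the seven-membered ring. β is the face of the bicycle that carries the C1 methyl, α the opposite face.
Assumption: the sense of induction of the chiral acid cannot be predicted, so the catalyst enantiomer is defined as the one that gives (R)-configured C1 in 11.

Step 1
Reactants: 1 3-chlorobutan-2-one
Product: 2 3-chloro-2-(trimethylsilyloxy)but-1-ene (racemic)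
Conditions: LDA, TMSCl (in-situ quench), THF, −78 °C
Reagents that add atoms: chlorotrimethylsilane, C[Si](C)(C)Cl
Why: Kinetic deprotonation of the methyl group by the hindered amide with immediate O-silylation (regioselective silyl enol ether formation) should give the 2-silyloxyallyl chloride.

Step 2
Reactants: 2 3-chloro-2-(trimethylsilyloxy)but-1-ene; 3 isoprene
Product: 4 2,5-dimethylcyclohept-4-en-1-one (racemic)
Conditions: AgClO4, isoprene (excess), MeNO2, 0 °C; aqueous work-up
Reagents that add atoms: isoprene (3), C=CC(C)=C
Why: Silver-assisted ionisation gives the 1-methyl-2-silyloxyallyl cation, which should undergo (4+3) cycloaddition with isoprene, bonding first from its unsubstituted terminus to C1 of the diene (tertiary allyl cation) so that the methyls end up 2,5; the single stereocentre is racemic and is erased in step 3.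

Step 3
Reactants: 4 2,5-dimethylcyclohept-4-en-1-one
Product: 6 2,5-dimethylcyclohepta-1,4-dien-1-yl trifluoromethanesulfonate, via bromomagnesium enolate 5 (not isolated)
Conditions: i-Pr2NMgBr (from EtMgBr, i-Pr2NH), Et2O, rt; then PhNTf2, THF, 0 °C to rt
Reagents that add atoms: N-phenylbis(trifluoromethanesulfonimide), FC(F)(F)S(=O)(=O)N(c1ccccc1)S(=O)(=O)C(F)(F)F
Why: The magnesium amide allows enolate equilibration to the more substituted (tetrasubstituted) enolate, which is O-sulfonylated (thermodynamic enol triflate formation) and thereby loses the stereocentre.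

Step 4
Reactants: 6 2,5-dimethylcyclohepta-1,4-dien-1-yl trifluoromethanesulfonate; 7 tributyl(vinyl)stannane; 8 carbon monoxide
Product: 9 1-(2,5-dimethylcyclohepta-1,4-dien-1-yl)prop-2-en-1-one
Conditions: CO (1 atm), Pd(PPh3)4 (cat.), LiCl, THF, 55 °C; BHT added on isolation, stored cold
Reagents that add atoms: tributyl(vinyl)stannane (7), C=C[Sn](CCCC)(CCCC)CCCC; carbon monoxide (8), [C-]#[O+]
Why: Carbonylative Stille coupling (oxidative addition of the alkenyl triflate, CO insertion, vinyl transfer from tin) should give the cross-conjugated dienone with the acyl group on the ring carbon that becomes C5.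

Step 5
Reactants: 9 1-(2,5-dimethylcyclohepta-1,4-dien-1-yl)prop-2-en-1-one
Product: 11 (3aR)-3a,6-dimethyl-3,3a,4,7-tetrahydroazulen-1(2H)-one, via cross-conjugated dienol 10 (not isolated)
Conditions: confined chiral imidodiphosphorimidate (IDPi) Brønsted acid (5 mol %, enantiomer chosen for (R)-11), toluene, 5 Å MS, −20 °C
Reagents that add atoms: none
Why: Proposed new method: the acid protonates the C4 carbonyl of 9 and the resulting hydroxypentadienyl cation (C2–C3–C4–C5–C1), ion-paired with the confined chiral anion, closes by thermal conrotatory 4π electrocyclisation between the unsubstituted terminus C2 and the fully substituted C1, after which the hydroxyallyl cation loses the C6 proton to the anion to give dienol 10, which tautomerises to 11. The closest known reaction types are the acid-promoted Nazarov cyclisation of cycloalkenyl vinyl ketones, known only in racemic form, and the enantioselective Nazarov cyclisation of simple acyclic divinyl ketones catalysed by confined imidodiphosphorimidate acids. The five-membered ring is closed by a single C1–C2 bond in a 4π-conrotatory electrocyclic mode. The only new stereocentre, the quaternary C1, is fixed by the sense of conrotation of the helical cation, and since 9 is achiral this sense can come only from the chiral anion pocket, which is why the catalyst enantiomer is chosen for (R). The step needs torquoselectivity, proton loss from C6 and not from C2, and activation of the carbonyl in preference to the C8=C9 alkene: C1 has no hydrogen, loss of the C6 proton gives the more substituted conjugated alkene, and the carbonyl oxygen is by far the most basic site at −20 °C.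

Step 6
Reactants: 11 (3aR)-3a,6-dimethyl-3,3a,4,7-tetrahydroazulen-1(2H)-one
Product: 13 (3aS)-3a,6-dimethyl-4,7-dihydroazulen-1(3aH)-one, via trimethylsilyl dienol ether 12 (not isolated)
Conditions: LDA, TMSCl, THF, −78 °C; then Pd(OAc)2, MeCN, rt
Reagents that add atoms: none
Why: Saegusa–Ito dehydrogenation: LDA removes the only α-proton it can reach through the lithium-bound transition state (C3, kinetic α′-deprotonation; the γ-protons at C7 point away from the carbonyl) and Pd(II) converts the silyl dienol ether into the C2=C3 enone without touching C1.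

Step 7
Reactants: 13 (3aS)-3a,6-dimethyl-4,7-dihydroazulen-1(3aH)-one
Product: 14 2α,3α-epoxide of 13 (C4 ketone, C5=C6 and C8=C9 retained)
Conditions: 30% H2O2, aq. NaOH (cat.), MeOH, 0 °C
Reagents that add atoms: hydrogen peroxide, OO
Why: Weitz–Scheffer nucleophilic epoxidation: hydroperoxide should add to C2 of the α-unsubstituted ring enone in preference to the α-substituted C5=C6 enone and enter anti to the C1 methyl, so the quaternary C1 places the epoxide oxygen on the α face.

Step 8
Reactants: 14 2α,3α-epoxide of 13
Product: 15 2α-hydroxy dienone (C2 OH α, C4 ketone, C5=C6, C8=C9)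
Conditions: SmI2 (2.2 equiv), MeOH, THF, −90 °C
Reagents that add atoms: none
Why: SmI2 reduction of an α,β-epoxy ketone: electron transfer to the ketone cleaves the Cα–O bond at C3 and the enolate is protonated at C3, so the C2–O bond and its α configuration are retained.

Step 9
Reactants: 15 2α-hydroxy dienone
Product: 16 2α-(tert-butyldimethylsilyloxy) dienone
Conditions: TBSOTf, 2,6-lutidine, CH2Cl2, −78 °C
Reagents that add atoms: tert-butyldimethylsilyl trifluoromethanesulfonate, CC(C)(C)[Si](C)(C)OS(=O)(=O)C(F)(F)F
Why: Silyl triflate protection of the hindered secondary alcohol masks the β-hydroxy ketone against base and keeps the two secondary hydroxyls of the target distinguishable.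

Step 10
Reactants: 16 2α-(tert-butyldimethylsilyloxy) dienone
Product: 17 5α,6α-epoxy ketone (2α-OTBS, C4 ketone, C8=C9)
Conditions: 30% H2O2, aq. LiOH (cat.), MeOH, 0 °C
Reagents that add atoms: hydrogen peroxide, OO
Why: Weitz–Scheffer epoxidation of the alkylidene cyclopentanone: hydroperoxide should attack C6 on the α face, opposite the C1 methyl that overhangs the β face, and ring closure then places the oxygen α at both C5 and C6, while the isolated C8=C9 alkene is inert to nucleophilic peroxide.

Step 11
Reactants: 17 5α,6α-epoxy ketone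
Product: 18 6α-hydroxy ketone with trans ring fusion (H5 α, 2α-OTBS, C4 ketone)
Conditions: SmI2 (2.2 equiv), MeOH, THF, −90 °C
Reagents that add atoms: none
Why: SmI2 cleavage of the C5–O bond of the epoxy ketone gives a samarium enolate held to the α-C6 alkoxide, and protonation by methanol at C5 on that α face, away from the C1 methyl, should set the trans ring fusion (H5 α) while the C6 carbinol keeps its α oxygen.

Step 12
Reactants: 18 6α-hydroxy ketone; 19 isopropylmagnesium chloride
Product: 20 4β,6α-diol (4α-isopropyl, 2α-OTBS, H5 α)
Conditions: i-PrMgCl, anhydrous CeCl3 (4 equiv each), THF, −78 to 0 °C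
Reagents that add atoms: isopropylmagnesium chloride (19), CC(C)[Mg]Cl
Why: Organocerium 1,2-addition: the weakly basic reagent should add to the hindered ketone without enolisation or retro-aldol, and with the C6 alkoxide chelating the carbonyl and the axial C1 methyl shielding the β face the isopropyl group enters from the α face, so the new C4 hydroxyl is β.

Step 13
Reactants: 20 4β,6α-diol; 21 4-methoxybenzoyl chloride
Product: 22 6α-(4-methoxybenzoate) of 20 (2α-OTBS, free 4β-OH)
Conditions: 4-MeOC6H4COCl, Et3N, DMAP, CH2Cl2, rt
Reagents that add atoms: 4-methoxybenzoyl chloride (21), COc1ccc(cc1)C(Cl)=O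
Why: DMAP-catalysed acylation takes place at the only secondary hydroxyl, because the tertiary C4 hydroxyl flanked by isopropyl does not react.

Step 14
Reactants: 22 6α-(4-methoxybenzoate) silyl ether
Product: 23 2α,4β-diol 6α-(4-methoxybenzoate)
Conditions: HF·pyridine, pyridine, THF, 0 °C to rt
Reagents that add atoms: none
Why: Fluoride-mediated cleavage of the silyl ether under buffered conditions should leave the aryl ester, the tertiary alcohol and the alkene intact.

Step 15
Reactants: 23 2α,4β-diol 6α-(4-methoxybenzoate); 24 acetic anhydride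
Product: 25 (1S,3R,3aS,4S,8aR)-1-acetoxy-3-hydroxy-6,8a-dimethyl-3-(propan-2-yl)-1,2,3,3a,4,5,8,8a-octahydroazulen-4-yl 4-methoxybenzoate (CNP0171090.1)
Conditions: Ac2O, pyridine, DMAP (cat.), CH2Cl2, 0 °C to rt
Reagents that add atoms: acetic anhydride (24), CC(=O)OC(C)=O
Why: DMAP-catalysed acetylation of the secondary C2 hydroxyl, with the hindered tertiary C4 hydroxyl left free, completes the target.

Compound list
1 | 3-chlorobutan-2-one (racemic) | CC(Cl)C(C)=O | starting material
2 | 3-chloro-2-(trimethylsilyloxy)but-1-ene (racemic) | C=C(O[Si](C)(C)C)C(C)Cl | intermediate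
3 | isoprene | C=CC(C)=C | starting material
4 | 2,5-dimethylcyclohept-4-en-1-one (racemic) | CC1CC=C(C)CCC1=O | intermediate
5 | bromomagnesium enolate of 4, tetrasubstituted (not isolated) | CC1=C(O[Mg]Br)CCC(C)=CC1 | intermediate
6 | 2,5-dimethylcyclohepta-1,4-dien-1-yl trifluoromethanesulfonate | CC1=C(OS(=O)(=O)C(F)(F)F)CCC(C)=CC1 | intermediate
7 | tributyl(vinyl)stannane | C=C[Sn](CCCC)(CCCC)CCCC | starting material
8 | carbon monoxide | [C-]#[O+] | starting material
9 | 1-(2,5-dimethylcyclohepta-1,4-dien-1-yl)prop-2-en-1-one | C=CC(=O)C1=C(C)CC=C(C)CC1 | intermediate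
10 | cross-conjugated dienol, enol form of 11 (not isolated) | OC1=CC[C@]2(C)CC=C(C)CC=C12 | intermediate
11 | (3aR)-3a,6-dimethyl-3,3a,4,7-tetrahydroazulen-1(2H)-one (C4 ketone, C5=C6, C8=C9, quaternary C1) | O=C1CC[C@]2(C)CC=C(C)CC=C12 | intermediate
12 | trimethylsilyl dienol ether of 11 (not isolated) | C[Si](C)(C)OC1=CC[C@]2(C)CC=C(C)CC=C12 | intermediate
13 | (3aS)-3a,6-dimethyl-4,7-dihydroazulen-1(3aH)-one (C2=C3 and C5=C6 flanking the C4 ketone) | O=C1C=C[C@]2(C)CC=C(C)CC=C12 | intermediate
14 | 2α,3α-epoxide of 13 (oxygen anti to the C1 methyl) | O=C1[C@@H]2O[C@@H]2[C@]3(C)CC=C(C)CC=C13 | intermediate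
15 | 2α-hydroxy dienone (C4 ketone, C5=C6, C8=C9) | O=C1C[C@H](O)[C@]2(C)CC=C(C)CC=C12 | intermediate
16 | 2α-(tert-butyldimethylsilyloxy) dienone | O=C1C[C@H](O[Si](C)(C)C(C)(C)C)[C@]2(C)CC=C(C)CC=C12 | intermediate
17 | 5α,6α-epoxy ketone (2α-OTBS) | O1[C@H]2CC(C)=CC[C@@]3(C)[C@@H](O[Si](C)(C)C(C)(C)C)CC(=O)[C@]123 | intermediate
18 | 6α-hydroxy ketone, trans-fused (H5 α, 2α-OTBS) | O[C@H]1CC(C)=CC[C@@]2(C)[C@@H](O[Si](C)(C)C(C)(C)C)CC(=O)[C@H]12 | intermediate
19 | isopropylmagnesium chloride | CC(C)[Mg]Cl | starting material
20 | 4β,6α-diol (4α-isopropyl, 2α-OTBS, H5 α) | O[C@H]1CC(C)=CC[C@@]2(C)[C@@H](O[Si](C)(C)C(C)(C)C)C[C@@](O)(C(C)C)[C@H]12 | intermediate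
21 | 4-methoxybenzoyl chloride | COc1ccc(cc1)C(Cl)=O | starting material
22 | 6α-(4-methoxybenzoate) of 20 | COc1ccc(cc1)C(=O)O[C@H]1CC(C)=CC[C@@]2(C)[C@@H](O[Si](C)(C)C(C)(C)C)C[C@@](O)(C(C)C)[C@H]12 | intermediate
23 | 2α,4β-diol 6α-(4-methoxybenzoate) | COc1ccc(cc1)C(=O)O[C@H]1CC(C)=CC[C@@]2(C)[C@@H](O)C[C@@](O)(C(C)C)[C@H]12 | intermediate
24 | acetic anhydride | CC(=O)OC(C)=O | starting material
25 | (1S,3R,3aS,4S,8aR)-1-acetoxy-3-hydroxy-6,8a-dimethyl-3-(propan-2-yl)-1,2,3,3a,4,5,8,8a-octahydroazulen-4-yl 4-methoxybenzoate | COc1ccc(C(=O)O[C@H]2CC(C)=CC[C@@]3(C)[C@@H](OC(C)=O)C[C@@](O)(C(C)C)[C@H]23)cc1 | target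

Total step count: 15. Longest linear sequence: 15 steps (1 to 25).

Steps most likely to fail

1. Step 5 (key step). The chiral anion may induce little torquoselectivity, because the unsubstituted vinyl terminus offers it little to differentiate. Competing processes are protonation of the C8=C9 alkene, migration of the ring alkenes into conjugation, polymerisation of the vinyl ketone and proton loss from C2. The fallback sets out from 9: an achiral Lewis acid (FeCl3, CH2Cl2, −30 to 0 °C) promotes the known Nazarov cyclisation of a cycloalkenyl vinyl ketone without induction and should give the racemic dienone F1. Preparative chromatography on a chiral stationary phase then separates 11 from the (3aS)-dienone F2, which is discarded, and the route is rejoined at 11.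

2. Step 10. Facial selectivity of the peroxide addition at C6 may be poor or reversed, since the fold of the cycloheptadiene ring can compete with the C1 methyl. The base may also eliminate the β-silyloxy group. The fallback sets out from 16 and fixes C6 by a directed reduction instead of by the epoxidation face. If the peroxide prefers the β face, the 5β,6β-epoxy ketone F3 is taken through the same SmI2 opening to the 6β-hydroxy ketone F4 and the same organocerium addition to the 6-epi diol F5. Dess–Martin oxidation of the secondary hydroxyl gives the 6-ketone F6. Reduction with Me4NBH(OAc)3 (MeCN/AcOH, −20 °C), in which the C4 hydroxyl binds boron and delivers hydride to the β face of C6 (hydroxyl-directed 1,3-anti reduction), then gives 20, where the route is rejoined.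

3. Step 12. Enolisation or β-hydride reduction of the hindered ketone by the secondary alkyl reagent may outrun addition, and the 2α-silyloxy group may erode α-face selectivity. The fallback sets out from 18: 2-propenylmagnesium bromide/CeCl3, an sp2 nucleophile that cannot transfer a β-hydride, should give the isopropenyl carbinol F7. Hydrogenation of its 1,1-disubstituted alkene with Wilkinson's catalyst (H2, RhCl(PPh3)3, benzene), which leaves the trisubstituted C8=C9 alkene, gives 20.

Further compounds
F1 | step 5 | racemic 3a,6-dimethyl-3,3a,4,7-tetrahydroazulen-1(2H)-one | O=C1CCC2(C)CC=C(C)CC=C12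
F2 | step 5 | (3aS)-3a,6-dimethyl-3,3a,4,7-tetrahydroazulen-1(2H)-one | O=C1CC[C@@]2(C)CC=C(C)CC=C12
F3 | step 10 | 5β,6β-epoxy ketone (2α-OTBS) | O1[C@@H]2CC(C)=CC[C@@]3(C)[C@@H](O[Si](C)(C)C(C)(C)C)CC(=O)[C@@]123
F4 | step 10 | 6β-hydroxy ketone, trans-fused (H5 α, 2α-OTBS) | O[C@@H]1CC(C)=CC[C@@]2(C)[C@@H](O[Si](C)(C)C(C)(C)C)CC(=O)[C@H]12
F5 | step 10 | 4β,6β-diol, 6-epimer of 20 | O[C@@H]1CC(C)=CC[C@@]2(C)[C@@H](O[Si](C)(C)C(C)(C)C)C[C@@](O)(C(C)C)[C@H]12
F6 | step 10 | 4β-hydroxy 6-ketone (4α-isopropyl, 2α-OTBS, H5 α) | O=C1CC(C)=CC[C@@]2(C)[C@@H](O[Si](C)(C)C(C)(C)C)C[C@@](O)(C(C)C)[C@H]12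
F7 | step 12 | 4β,6α-diol with 4α-isopropenyl (2α-OTBS, H5 α) | O[C@H]1CC(C)=CC[C@@]2(C)[C@@H](O[Si](C)(C)C(C)(C)C)C[C@@](O)(C(C)=C)[C@H]12
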